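## Retrosynthetic overview

- Target ⇐ keto aldehyde by enzymatic ketone reduction and borohydride aldehyde reduction ⇐ Michael addition of a C6 aldehyde to ethyl vinyl ketone ⇐ C6 ketone by Wittig homologation.
- Piperidine ring D ⇐ double Mannich annulation (MeNH2, 2 CH2O) across C7/C17 of a tricyclic cycloheptenone; the C10=C11 alkene comes from migration of a C9=C10 alkene.
- Key disconnection: C17–C11 and C7–C8 together, by intramolecular (4+3) cycloaddition of an oxyallyl cation (an electrophilic ketone α-carbon, the umpoled enolate) onto a tethered 1-vinylcyclopentene.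
- Cycloaddition precursor ⇐ α-chloro ketone (ester enolate + methyl vinyl ketone, then NCS) ⇐ (S)-diene ester ⇐ cyclopentenone by asymmetric Mukaiyama–Michael addition, triflation and Stille coupling.
- Ring order: A (bought) → B and C together in the (4+3) step → D (Mannich) → C6 quaternary centre and side chain last.

Atom labels: C1–C5 = 3-hydroxypentyl chain (carbinol C3) on C6; C6′ = CH2OH carbon on C6; ring A = C10, C11, C12, C13, C14; ring B (CO2Me on C15) = C11, C12, C15, C16, C17; ring C = C6, C7, C8, C9, C10, C11, C17; ring D = C6, C7, C20, N19, C18, C17.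

Assumption: the (R)-oxazaborolidinium catalyst of step 1 is taken to give the (S) adduct (its enantiomer is used if the sense proves opposite), and the Prelog-type dehydrogenase of step 10 is taken to give the (3S) alcohol.

## Route

Step 1
Reactants: 1 cyclopent-2-en-1-one; 2 tert-butyl[(1-methoxyethenyl)oxy]dimethylsilane
Product: 4 methyl 2-[(1S)-3-(trifluoromethanesulfonyloxy)cyclopent-2-en-1-yl]acetate, via silyl enol ether 3 (not isolated)
Conditions: (R)-o-tolyl-oxazaborolidinium triflimide (20 mol %), Ph3PO (25 mol %), toluene, −20 °C; then CsF, PhNTf2, DME, 23 °C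
Reagents that add atoms: N-phenylbis(trifluoromethanesulfonimide), O=S(=O)(N(c1ccccc1)S(=O)(=O)C(F)(F)F)C(F)(F)F
Why: In this catalytic asymmetric Mukaiyama–Michael addition the chiral boron cation binds the enone and shields one face so that the ketene silyl acetal sets C12 as (S), and the silyl enol ether formed by silyl transfer is opened by fluoride to the regiodefined C10=C11 enolate, which is O-triflated (conjugate addition with enolate trapping).

Step 2
Reactants: 4 methyl 2-[(1S)-3-(trifluoromethanesulfonyloxy)cyclopent-2-en-1-yl]acetate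
Product: 5 methyl 2-[(1S)-3-ethenylcyclopent-2-en-1-yl]acetate
Conditions: Bu3SnCH=CH2, Pd(PPh3)4 (zerovalent palladium, 5 mol %), LiCl, THF, 65 °C
Reagents that add atoms: tributyl(ethenyl)stannane, C=C[Sn](CCCC)(CCCC)CCCC
Why: Stille cross-coupling of the enol triflate with the vinylstannane gives the 1,3-diene without touching the allylic stereocentre C12.

Step 3
Reactants: 5 methyl 2-[(1S)-3-ethenylcyclopent-2-en-1-yl]acetate; 6 but-3-en-2-one
Product: 9 methyl 4-chloro-2-[(1R)-3-ethenylcyclopent-2-en-1-yl]-5-oxohexanoate (epimers at C15/C17), via ketene silyl acetal 7 (not isolated), via silyl enol ether 8 (not isolated)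
Conditions: LiN(iPr)2, THF, −78 °C, then Me3SiCl; evaporate, MeCN, 6, 25 °C; then NCS, THF, 0 °C
Reagents that add atoms: N-chlorosuccinimide, O=C1CCC(=O)N1Cl
Why: The ketene silyl acetal of the ester undergoes an uncatalysed Mukaiyama–Michael addition to methyl vinyl ketone that delivers the internal silyl enol ether regiospecifically, so electrophilic chlorination with NCS places chlorine at C17, while the C15 and C17 centres form as mixtures that converge in steps 5 and 8.

Step 4
Reactants: 9 methyl 4-chloro-2-[(1R)-3-ethenylcyclopent-2-en-1-yl]-5-oxohexanoate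
Product: 11 tricyclic keto ester (rings A/B/C; C6 ketone; C9=C10 alkene; H11 cis to H12; 11S,12R; epimers at C15/C17), via oxyallyl cation 10 (not isolated)
Conditions: Et3N (3 equiv), CF3CH2OH, 0.01 M, 0 °C to 25 °C
Reagents that add atoms: none
Why: Triethylamine in trifluoroethanol enolises the methyl group and ionises the chloride to an oxyallyl cation, an electrophilic ketone α-carbon, which is captured by the tethered 1-vinylcyclopentene in a Föhlisch–Harmata intramolecular (4+3) cycloaddition that forms C17–C11 and C7–C8, closes rings B and C at once, and sets H11 cis to H12 because the three-atom tether can only reach the diene face that carries it.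

Step 5
Reactants: 11 tricyclic keto ester
Product: 12 tetracyclic amino ketone with C9=C10 alkene (8-methyl-8-azabicyclo[4.3.1]decan-10-one core fused to rings A/B; 7S,11R,12R,17R; C15 epimers)
Conditions: MeNH2·HCl, (CH2O)n, cat. HCl, EtOH, reflux; aq. NaOH work-up
Reagents that add atoms: methylamine hydrochloride, CN.Cl; paraformaldehyde (as formaldehyde), C=O
Why: In this double Mannich (Robinson–Schöpf-type) annulation the enol toward C17 is aminomethylated on the convex face of the cis-fused diquinane (anti to C10 and ring A), which erases the C17 mixture, and the second iminium closes onto C7 on the same face because only a cis 1,3-bridge can form.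

Step 6
Reactants: 12 tetracyclic amino ketone with C9=C10 alkene
Product: 13 tetracyclic amino ketone with C10=C11 alkene (7S,12S,17R; C15 epimers)
Conditions: Co(tBu4-salen)Cl (trivalent cobalt, 5 mol %), PhSiH3 (6 mol %), benzene, 25 °C
Reagents that add atoms: none
Why: Hydrogen-atom-transfer olefin isomerisation (the cobalt hydride adds H to C9 to give the tertiary C10 radical, which loses H11) moves the trisubstituted alkene to the tetrasubstituted C10=C11 position, where the hindered alkene no longer re-enters the cycle and cannot conjugate with the ketone because C17 is quaternary.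

Step 7
Reactants: 13 tetracyclic amino ketone with C10=C11 alkene
Product: 14 methyl enol ether (C6=CH–OMe; E/Z mixture; 7R,12S,17S; C15 epimers)
Conditions: Ph3P(CH2OMe)Cl, KOtBu, THF, 0 °C to 50 °C
Reagents that add atoms: (methoxymethyl)triphenylphosphonium chloride, COC[P+](c1ccccc1)(c1ccccc1)c1ccccc1.[Cl-]
Why: Wittig methoxymethylenation of the bridging ketone, which cannot enolise because both α-carbons are bridgeheads, installs the future C6′ carbon.

Step 8
Reactants: 14 methyl enol ether
Product: 17 C6 aldehyde (7R,12S,15S,17R; C6 epimers), via lithium ester enolate 15 (not isolated), via (15S)-enol ether 16 (not isolated)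
Conditions: LiN(iPr)2, THF, −78 °C; 2,6-di-tert-butyl-4-methylphenol, −78 °C; then 1 M HCl, THF, 25 °C
Reagents that add atoms: water, O
Why: The only acidic C–H is at C15, so the ester enolate is protonated kinetically by the bulky phenol from the convex face (syn to C18, anti to ring A and the cycloheptene), which converges both epimers to (15S), and acid hydrolysis of the enol ether then gives the aldehyde.

Step 9
Reactants: 17 C6 aldehyde; 18 pent-1-en-3-one
Product: 19 keto aldehyde (C6 carries CHO and 3-oxopentyl; 6S,7R,12S,15S,17S)
Conditions: DBU (0.2 equiv), MeCN, 0 °C to 25 °C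
Reagents that add atoms: none
Why: Base-catalysed Michael addition of the α,α-disubstituted aldehyde enolate to ethyl vinyl ketone creates the C6 quaternary centre, with the enone expected to approach the exocyclic enolate from the piperidine face because the cycloheptene bridge and the endo ester block the other face.

Step 10
Reactants: 19 keto aldehyde
Product: 21 CNP0291564.1 (3S,6S,7R,12S,15S,17S), via (3S)-hydroxy aldehyde 20 (not isolated)
Conditions: alcohol dehydrogenase ADH-A (Rhodococcus ruber, Prelog-selective), NAD+ (cat.), iPrOH, phosphate buffer pH 7.5, 30 °C; then NaBH4, MeOH, 0 °C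
Reagents that add atoms: none
Why: In this biocatalytic ketone reduction the Prelog-selective dehydrogenase distinguishes the small ethyl group from the long chain and gives the (3S)-alcohol with isopropanol as hydride donor, and sodium borohydride then reduces the hindered aldehyde (in equilibrium with its lactol) without touching the methyl ester.

## Compound list

1 | cyclopent-2-en-1-one | O=C1C=CCC1 | starting material
2 | tert-butyl[(1-methoxyethenyl)oxy]dimethylsilane | C=C(OC)O[Si](C)(C)C(C)(C)C | starting material
3 | methyl 2-[(1S)-3-(tert-butyldimethylsilyloxy)cyclopent-2-en-1-yl]acetate | COC(=O)C[C@H]1C=C(O[Si](C)(C)C(C)(C)C)CC1 | intermediate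
4 | methyl 2-[(1S)-3-(trifluoromethanesulfonyloxy)cyclopent-2-en-1-yl]acetate | COC(=O)C[C@H]1C=C(OS(=O)(=O)C(F)(F)F)CC1 | intermediate
5 | methyl 2-[(1S)-3-ethenylcyclopent-2-en-1-yl]acetate | COC(=O)C[C@H]1C=C(C=C)CC1 | intermediate
6 | but-3-en-2-one | CC(=O)C=C | starting material
7 | trimethylsilyl ketene acetal of 5 | COC(O[Si](C)(C)C)=C[C@H]1C=C(C=C)CC1 | intermediate
8 | methyl 2-[(1R)-3-ethenylcyclopent-2-en-1-yl]-5-(trimethylsilyloxy)hex-4-enoate | CC(O[Si](C)(C)C)=CCC(C(=O)OC)[C@H]1C=C(C=C)CC1 | intermediate
9 | methyl 4-chloro-2-[(1R)-3-ethenylcyclopent-2-en-1-yl]-5-oxohexanoate (epimers at C15/C17) | CC(=O)C(Cl)CC(C(=O)OC)[C@H]1C=C(C=C)CC1 | intermediate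
10 | oxyallyl cation (2-oxidoallyl zwitterion) from 9 | C=C([O-])[CH+]CC(C(=O)OC)[C@H]1C=C(C=C)CC1 | intermediate
11 | tricyclic keto ester; C6 ketone, C9=C10 alkene, H11 cis to H12; (11S,12R); epimers at C15/C17 | O=C1CCC=C2[C@H]3[C@@H](CC2)C(C(=O)OC)CC31 | intermediate
12 | tetracyclic amino ketone with C9=C10 alkene; (7S,11R,12R,17R); C15 epimers | O=C1[C@H]2CC=C3[C@H]4[C@@H](CC3)C(C(=O)OC)C[C@]41CN(C)C2 | intermediate
13 | tetracyclic amino ketone with C10=C11 alkene; (7S,12S,17R); C15 epimers | O=C1[C@H]2CCC3=C4[C@@H](CC3)C(C(=O)OC)C[C@]41CN(C)C2 | intermediate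
14 | methyl enol ether of 13 (C6=CH–OMe; E/Z and C15 mixtures); (7R,12S,17S) | COC=C1[C@H]2CCC3=C4[C@@H](CC3)C(C(=O)OC)C[C@]41CN(C)C2 | intermediate
15 | lithium enolate of the C15 ester of 14 | COC=C1[C@H]2CCC3=C4[C@@H](CC3)C(=C([O-])OC)C[C@]41CN(C)C2.[Li+] | intermediate
16 | (15S)-enol ether; (7R,12S,15S,17S) | COC=C1[C@H]2CCC3=C4[C@@H](CC3)[C@@H](C(=O)OC)C[C@]41CN(C)C2 | intermediate
17 | C6 aldehyde; (7R,12S,15S,17R); C6 epimers | O=CC1[C@H]2CCC3=C4[C@@H](CC3)[C@@H](C(=O)OC)C[C@]41CN(C)C2 | intermediate
18 | pent-1-en-3-one | CCC(=O)C=C | starting material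
19 | keto aldehyde (C6: CHO and 3-oxopentyl); (6S,7R,12S,15S,17S) | CCC(=O)CC[C@]1(C=O)[C@H]2CCC3=C4[C@@H](CC3)[C@@H](C(=O)OC)C[C@]41CN(C)C2 | intermediate
20 | (3S)-hydroxy aldehyde (in equilibrium with its lactol); (3S,6S,7R,12S,15S,17S) | CC[C@H](O)CC[C@]1(C=O)[C@H]2CCC3=C4[C@@H](CC3)[C@@H](C(=O)OC)C[C@]41CN(C)C2 | intermediate
21 | CNP0291564.1; (3S,6S,7R,12S,15S,17S) | CC[C@H](O)CC[C@]1(CO)[C@H]2CCC3=C4[C@@H](CC3)[C@@H](C(=O)OC)C[C@]41CN(C)C2 | target

## Step count and risks

Total steps: 10. Longest linear sequence: 10 (the route is fully linear from cyclopent-2-en-1-one).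

Three steps most likely to fail:

**Step 4, the (4+3) cycloaddition.** A mono-alkyl acyclic oxyallyl cation may give Favorskii or solvolysis products before the diene captures it. The fallback sets out from 9 and replaces the free zwitterion by an O-silylated allyl cation. Kinetic deprotonation of the methyl group (LiN(iPr)2, Me3SiCl, THF, −78 °C) gives the 2-(trimethylsilyloxy)allyl chloride F1. AgClO4 in nitromethane at −20 °C then abstracts chloride to a 2-siloxyallyl cation, which undergoes the same intramolecular (4+3) closure under non-basic, non-nucleophilic conditions. Desilylation on work-up brings the route back at 11.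

**Step 6, the alkene migration.** The catalyst may stall on the amine or stop at the C10=C14 isomer. The fallback sets out from 12 and moves the double bond by stoichiometric addition and elimination. Dry HCl in CH2Cl2 at 0 °C adds across C9=C10 in the Markovnikov sense to give the tertiary C10 chloride F2 (free base after bicarbonate wash). LiBr and Li2CO3 in DMF at 120 °C then eliminate HCl through the tertiary cation to the most substituted alkene, coming back at 13.

**Step 9, the C6 quaternary centre.** The face argument is the weakest stereochemical call in the route; ethyl vinyl ketone may add from the cycloheptene face and give the C6 epimer. The fallback sets out from 17 and exchanges the roles of the two C6 substituents, so that the same facial preference gives the right centre. Aldol reaction with aqueous formaldehyde (cat. K2CO3, THF) puts CH2OH on the face the electrophile prefers and gives the hydroxymethyl aldehyde F3. Its formyl group is extended by Wittig reaction with 1-(triphenylphosphoranylidene)butan-2-one to the (E)-enone F4. Hydrogenation of the enone C=C (H2, palladium on carbon, EtOAc; the tetrasubstituted ring alkene is inert) gives the hydroxy ketone F5. The dehydrogenase reduction of step 10 then brings the route back at 21.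

Further compounds
F1 | step 4 | methyl 4-chloro-2-[(1R)-3-ethenylcyclopent-2-en-1-yl]-5-(trimethylsilyloxy)hex-5-enoate | C=C(O[Si](C)(C)C)C(Cl)CC(C(=O)OC)[C@H]1C=C(C=C)CC1
F2 | step 6 | C10-chloro tetracyclic amino ketone (HCl adduct of 12; C10 and C15 epimers) | O=C1[C@H]2CCC3(Cl)[C@H]4[C@@H](CC3)C(C(=O)OC)C[C@]41CN(C)C2
F3 | step 9 | hydroxymethyl aldehyde (C6: CHO on the piperidine face, CH2OH on the cycloheptene face) | O=C[C@]1(CO)[C@H]2CCC3=C4[C@@H](CC3)[C@@H](C(=O)OC)C[C@]41CN(C)C2
F4 | step 9 | (E)-enone (C6: CH2OH and 3-oxopent-1-enyl) | CCC(=O)/C=C/[C@]1(CO)[C@H]2CCC3=C4[C@@H](CC3)[C@@H](C(=O)OC)C[C@]41CN(C)C2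
F5 | step 9 | hydroxy ketone (C6: CH2OH and 3-oxopentyl; hemiketal tautomer in equilibrium) | CCC(=O)CC[C@]1(CO)[C@H]2CCC3=C4[C@@H](CC3)[C@@H](C(=O)OC)C[C@]41CN(C)C2
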